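**Plan**

1. Rings are lettered A–H along the chain: A (terminal phenoxy), B and C (dibenzofuran), D (dioxin-fused ring, with D1 and D6 its dioxin carbons, D2 bearing the free OH, D4 an OH and D5 the oxygen to ring E), E–F (biaryl), G and H (phenoxy units).
2. Retrosynthesis cuts, in order: all O–CH3 bonds and one O–Si bond; the D5–O–E aryl ether (A–D phenol plus E–F–G–H bromide); the two aryl–O bonds from the ring C catechol oxygens to D1 and D6; then the ring A ether, the B–C bond of the furan and the B–O–C ether.
3. Enabling feature: D2 and D5, the carbons flanking the dioxin carbons, both carry oxygen and are para to each other. Ring D can therefore arrive as a 1,4-benzoquinone whose C2 and C3 (D1, D6) bear chlorine and whose methoxy (the D4 oxygen) fixes the orientation.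
4. Forward order: ring C phenol → diaryl ether with ring B (SNAr) → furan closure (Pd direct arylation) → ring A ether → dioxin ring on the dichloroquinone → reduction, monosilylation, union with the arm (from a symmetrical dibromobiaryl and the G–H phenol) → desilylation and demethylation.
5. Stereochemistry: the target has no stereocentre and its E–F axis carries no descriptor, so nothing has to be controlled.

Key step: step 14

Assumption: 2-fluoro-4,6-dimethoxybenzaldehyde and 2,4,6-trimethoxyphenol are taken as purchasable building blocks (each is otherwise one standard step from 1-fluoro-3,5-dimethoxybenzene or 2,4,6-trimethoxybenzaldehyde). Dibenzofuran locants used below: 1–3 on ring C (1 = bay position), 6, 7 and 9 on ring B.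

**Ring A–B–C fragment**

Step 1
Reactants: 1 3,4-dihydroxy-5-methoxybenzaldehyde
Product: 2 4-(benzyloxy)-3-hydroxy-5-methoxybenzaldehyde
Conditions: BnBr (1.0 equiv), Li2CO3, DMF, 50 °C
Reagents that add atoms: benzyl bromide, BrCc1ccccc1
Why: The 4-hydroxyl, para to the aldehyde, is the more acidic phenol, so the weak base forms its phenoxide selectively and Williamson etherification gives the 4-benzyl ether, as in the known selective 4-O-alkylation of this catechol aldehyde.

Step 2
Reactants: 2 4-(benzyloxy)-3-hydroxy-5-methoxybenzaldehyde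
Product: 3 4-(benzyloxy)-2-bromo-3-hydroxy-5-methoxybenzaldehyde
Conditions: Br2 (1.05 equiv), NaOAc, AcOH, rt
Reagents that add atoms: bromine, BrBr
Why: Electrophilic aromatic bromination is steered by the free 3-hydroxyl to its ortho carbon C2 (also para to the 5-methoxy), the same outcome as the bromination of isovanillin to 2-bromoisovanillin, and this marks the future furan carbon of ring C.

Step 3
Reactants: 3 4-(benzyloxy)-2-bromo-3-hydroxy-5-methoxybenzaldehyde
Product: 4 4-(benzyloxy)-2-bromo-5-methoxy-3-(methoxymethoxy)benzaldehyde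
Conditions: MOMCl, iPr2NEt, CH2Cl2, 0 °C to rt
Reagents that add atoms: chloromethyl methyl ether, COCCl
Why: Standard acetal protection of a phenol; an acetal and not a second benzyl ether is placed next to the bromide so that no benzylic arene can intercept the aryl–palladium species of step 6.

Step 4
Reactants: 4 4-(benzyloxy)-2-bromo-5-methoxy-3-(methoxymethoxy)benzaldehyde
Product: 6 4-(benzyloxy)-2-bromo-5-methoxy-3-(methoxymethoxy)phenol, via aryl formate 5 (not isolated)
Conditions: mCPBA, CH2Cl2, 0 °C to rt; then K2CO3 (cat.), MeOH, rt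
Reagents that add atoms: 3-chloroperoxybenzoic acid, OOC(=O)c1cccc(Cl)c1
Why: Baeyer–Villiger (Dakin-type) oxidation, in which the electron-rich aryl group with a para-alkoxy substituent migrates to oxygen and methanolysis of the formate releases the phenol.

Step 5
Reactants: 6 4-(benzyloxy)-2-bromo-5-methoxy-3-(methoxymethoxy)phenol; 7 2-fluoro-4,6-dimethoxybenzaldehyde
Product: 8 2-[4-(benzyloxy)-2-bromo-5-methoxy-3-(methoxymethoxy)phenoxy]-4,6-dimethoxybenzaldehyde
Conditions: K2CO3, DMF, 110 °C
Reagents that add atoms: none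
Why: Nucleophilic aromatic substitution in which the ortho-formyl group stabilises the Meisenheimer adduct and fluoride leaves; the formyl group is kept as the masked ring B oxygen that will carry ring A.

Step 6
Reactants: 8 2-[4-(benzyloxy)-2-bromo-5-methoxy-3-(methoxymethoxy)phenoxy]-4,6-dimethoxybenzaldehyde
Product: 9 2-(benzyloxy)-3,7,9-trimethoxy-1-(methoxymethoxy)dibenzo[b,d]furan-6-carbaldehyde
Conditions: Pd(OAc)2 (5 mol %), PCy3·HBF4, K2CO3, PivOH (30 mol %), DMA, 120 °C
Reagents that add atoms: none
Why: Intramolecular palladium-catalysed direct arylation (zerovalent palladium inserts into C–Br, pivalate-assisted concerted metalation–deprotonation at the only C–H ortho to the ether oxygen on ring B, reductive elimination) closes the furan ring with the regiochemistry fixed by the bromide.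

Step 7
Reactants: 9 2-(benzyloxy)-3,7,9-trimethoxy-1-(methoxymethoxy)dibenzo[b,d]furan-6-carbaldehyde
Product: 11 2-(benzyloxy)-3,7,9-trimethoxy-1-(methoxymethoxy)dibenzo[b,d]furan-6-ol, via dibenzofuranyl formate 10 (not isolated)
Conditions: mCPBA, CH2Cl2, 0 °C to rt; then K2CO3 (cat.), MeOH, rt
Reagents that add atoms: 3-chloroperoxybenzoic acid, OOC(=O)c1cccc(Cl)c1
Why: Baeyer–Villiger oxidation of an aldehyde flanked by two oxygen-bearing carbons and para to a methoxy group, so aryl migration is strongly favoured, and the phenol is freed only after the peracid has been removed.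

Step 8
Reactants: 11 2-(benzyloxy)-3,7,9-trimethoxy-1-(methoxymethoxy)dibenzo[b,d]furan-6-ol; 12 1-bromo-3,5-dimethoxybenzene
Product: 13 2-(benzyloxy)-6-(3,5-dimethoxyphenoxy)-3,7,9-trimethoxy-1-(methoxymethoxy)dibenzo[b,d]furan
Conditions: CuI (10 mol %), picolinic acid, K3PO4, DMSO, 90 °C
Reagents that add atoms: none
Why: Ullmann diaryl ether synthesis with a picolinic acid-ligated copper catalyst, which accepts ortho-substituted phenols and unhindered electron-rich aryl bromides.

Step 9
Reactants: 13 2-(benzyloxy)-6-(3,5-dimethoxyphenoxy)-3,7,9-trimethoxy-1-(methoxymethoxy)dibenzo[b,d]furan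
Product: 14 6-(3,5-dimethoxyphenoxy)-3,7,9-trimethoxy-1-(methoxymethoxy)dibenzo[b,d]furan-2-ol
Conditions: H2 (1 atm), 10% Pd/C, EtOAc/MeOH, rt
Reagents that add atoms: none
Why: Catalytic hydrogenolysis cleaves only the benzyl ether, while acetal, methyl and diaryl ethers are inert.

Step 10
Reactants: 14 6-(3,5-dimethoxyphenoxy)-3,7,9-trimethoxy-1-(methoxymethoxy)dibenzo[b,d]furan-2-ol
Product: 15 6-(3,5-dimethoxyphenoxy)-3,7,9-trimethoxy-1-(methoxymethoxy)-2-[(triisopropylsilyl)oxy]dibenzo[b,d]furan
Conditions: TIPSCl, imidazole, DMF, 40 °C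
Reagents that add atoms: chlorotriisopropylsilane, CC(C)[Si](Cl)(C(C)C)C(C)C
Why: Silyl ether formation on the only free phenol, as practised for 2,6-dioxygenated phenols; this oxygen becomes the latent second nucleophile of the key step.

Step 11
Reactants: 15 6-(3,5-dimethoxyphenoxy)-3,7,9-trimethoxy-1-(methoxymethoxy)-2-[(triisopropylsilyl)oxy]dibenzo[b,d]furan
Product: 16 6-(3,5-dimethoxyphenoxy)-3,7,9-trimethoxy-2-[(triisopropylsilyl)oxy]dibenzo[b,d]furan-1-ol
Conditions: conc. HCl (cat.), MeOH/THF, 40 °C
Reagents that add atoms: none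
Why: Acid-catalysed acetal exchange removes the methoxymethyl group, while the bulky aryl silyl ether tolerates dilute acid and does not migrate to the neighbouring oxygen under acidic conditions.

**Quinone**

Step 12
Reactants: 17 3,4-dichloroanisole
Product: 20 2,3-dichloro-6-methoxyphenol, via aryllithium 18 (not isolated), via lithium arylborate 19 (not isolated)
Conditions: LiN(iPr)2, THF, −78 °C; B(OMe)3, −78 to 0 °C; then H2O2, AcOH, 0 °C to rt
Reagents that add atoms: hydrogen peroxide, OO
Why: Directed ortho-metalation at C2, the position flanked by methoxy and chlorine, followed by borylation and oxidative carbon-to-oxygen migration of the arylborate, places the hydroxyl without regiochemical ambiguity.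

Step 13
Reactants: 20 2,3-dichloro-6-methoxyphenol
Product: 21 2,3-dichloro-5-methoxy-1,4-benzoquinone
Conditions: (KSO3)2NO (2.2 equiv), KH2PO4, H2O/acetone, rt
Reagents that add atoms: potassium nitrosodisulfonate, [K+].[K+].[O]N(S(=O)(=O)[O-])S(=O)(=O)[O-]
Why: Teuber oxidation, in which the nitroxyl radical abstracts the phenolic hydrogen and a second equivalent delivers oxygen to the free para position, the standard route from guaiacols to methoxy-para-quinones.

**Dioxin ring and ring D**

Step 14
Reactants: 16 6-(3,5-dimethoxyphenoxy)-3,7,9-trimethoxy-2-[(triisopropylsilyl)oxy]dibenzo[b,d]furan-1-ol; 21 2,3-dichloro-5-methoxy-1,4-benzoquinone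
Product: 24 ring A–B–C–D dioxin quinone (1,4-dioxin ring joining O1 and O2 of the dibenzofuran to the two former C–Cl carbons; O1 on the quinone carbon next to the carbonyl that neighbours the quinone C–H; quinone methoxy retained), via aryloxychloroquinone 22 (not isolated), via chloroquinone phenoxide 23 (not isolated)
Conditions: 21 (1.1 equiv), MeCN, −20 °C, K2CO3 added last, to 0 °C; then CsF, 0 °C to rt
Reagents that add atoms: none
Why: K2CO3 forms the bay phenoxide of 16, which adds to C2 of 21, the chlorine-bearing carbon conjugated to the C4 carbonyl that the vinylogous-ester methoxy does not deactivate (the position para to the methoxy carbon), and loss of chloride gives 22. Fluoride then cleaves the silyl ether, and phenoxide 23 adds to the remaining C–Cl carbon and expels chloride, so both hindered aryl–O bonds are made at quinone carbons without a metal. The closest known reaction is the condensation of catechols with 2,3-dihalo-1,4-quinones such as 2,3-dichloro-1,4-naphthoquinone or chloranil to dibenzodioxin quinones by double addition–elimination. The 1,4-dioxin ring closes by 6-exo-trig attack of the phenoxide on the chloro-enone carbon followed by elimination, and no stereocentre is formed. The step needs one orientation of two unsymmetrical partners: the quinone methoxy decides which C–Cl carbon is attacked first, and the silyl ether ensures that only the bay oxygen is nucleophilic at that stage. Base is added last at low temperature so that the phenoxide is trapped by the quinone before silyl migration, and the tethered second attack is expected to outrun ipso exchange.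

Step 15
Reactants: 24 ring A–B–C–D dioxin quinone
Product: 25 ring A–B–C–D hydroquinone (ring D with free hydroxyls at D2 and D5)
Conditions: Na2S2O4, EtOAc/H2O, rt, under argon
Reagents that add atoms: none
Why: Dithionite reduces the quinone to the hydroquinone by two-electron transfer and leaves all aryl ethers untouched.

Step 16
Reactants: 25 ring A–B–C–D hydroquinone
Product: 26 ring A–B–C–D phenol with the D2 oxygen as triisopropylsilyl ether and the D5 hydroxyl free
Conditions: TIPSCl (1.05 equiv), imidazole, DMF, −10 °C to rt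
Reagents that add atoms: chlorotriisopropylsilane, CC(C)[Si](Cl)(C(C)C)C(C)C
Why: Steric discrimination in silyl ether formation, since the D2 hydroxyl has a ring C–H as one neighbour whereas the D5 hydroxyl is flanked by methoxy and dioxin oxygen, so the bulky chlorosilane reacts at D2.

**Arm E–F–G–H**

Step 17
Reactants: 12 1-bromo-3,5-dimethoxybenzene
Product: 27 1-bromo-2-iodo-3,5-dimethoxybenzene
Conditions: N-iodosuccinimide, CF3CO2H (cat.), MeCN, rt
Reagents that add atoms: N-iodosuccinimide, O=C1CCC(=O)N1I
Why: Electrophilic aromatic iodination occurs ortho to bromine and para to a methoxy group, the position preferred over the crowded carbon between the two methoxy groups.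

Step 18
Reactants: 27 1-bromo-2-iodo-3,5-dimethoxybenzene (two molecules)
Product: 28 2,2'-dibromo-4,4',6,6'-tetramethoxy-1,1'-biphenyl
Conditions: Cu powder (activated), DMF, 140 °C
Reagents that add atoms: none
Why: Classical Ullmann biaryl homocoupling in which copper inserts only into the weaker C–I bond, so both bromides survive and a symmetrical tetra-ortho-substituted biaryl results, as known for other 2-bromoiodoarenes.

Step 19
Reactants: 29 2,4,6-trimethoxyphenol; 7 2-fluoro-4,6-dimethoxybenzaldehyde
Product: 30 2,4-dimethoxy-6-(2,4,6-trimethoxyphenoxy)benzaldehyde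
Conditions: K2CO3, DMF, 120 °C
Reagents that add atoms: none
Why: Nucleophilic aromatic substitution of the formyl-activated fluoride by an electron-rich phenoxide, the same reaction as in step 5.

Step 20
Reactants: 30 2,4-dimethoxy-6-(2,4,6-trimethoxyphenoxy)benzaldehyde
Product: 32 2,4-dimethoxy-6-(2,4,6-trimethoxyphenoxy)phenol, via aryl formate 31 (not isolated)
Conditions: mCPBA, CH2Cl2, 0 °C to rt; then K2CO3 (cat.), MeOH, rt
Reagents that add atoms: 3-chloroperoxybenzoic acid, OOC(=O)c1cccc(Cl)c1
Why: Baeyer–Villiger oxidation of a 2,4,6-trioxygenated benzaldehyde, whose aryl group migrates readily, gives the central phenol of ring G after formate methanolysis.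

Step 21
Reactants: 32 2,4-dimethoxy-6-(2,4,6-trimethoxyphenoxy)phenol; 28 2,2'-dibromo-4,4',6,6'-tetramethoxy-1,1'-biphenyl
Product: 33 2-bromo-2'-[2,4-dimethoxy-6-(2,4,6-trimethoxyphenoxy)phenoxy]-4,4',6,6'-tetramethoxy-1,1'-biphenyl (arm bromide)
Conditions: 28 (3 equiv), CuI (20 mol %), picolinic acid, K3PO4, DMSO, 100 °C
Reagents that add atoms: none
Why: Ullmann diaryl ether synthesis under picolinic acid-ligated copper catalysis, a system developed for hindered phenols and ortho-substituted aryl halides; the excess of the symmetrical dibromide holds the reaction at mono-substitution and makes the site of attack irrelevant.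

**Union and deprotection**

Step 22
Reactants: 26 ring A–B–C–D phenol (D2 silyl ether, D5 hydroxyl free); 33 arm bromide
Product: 34 pentadeca-O-methyl D2-O-triisopropylsilyl ether of the target
Conditions: Pd(OAc)2 (10 mol %), tBuXPhos, K3PO4, toluene, 100 °C
Reagents that add atoms: none
Why: Palladium-catalysed diaryl ether cross-coupling (Buchwald–Hartwig-type C–O coupling), in which a bulky di-tert-butylbiarylphosphine promotes oxidative addition to the electron-rich ortho-substituted bromide and reductive elimination from the crowded arylpalladium phenoxide, while K3PO4 in toluene leaves the aryl silyl ether in place.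

Step 23
Reactants: 34 pentadeca-O-methyl D2-O-triisopropylsilyl ether of the target
Product: 35 pentadeca-O-methyl ether of the target (D2 hydroxyl free)
Conditions: Bu4NF, AcOH, THF, 0 °C
Reagents that add atoms: none
Why: Fluoride-induced cleavage of the aryl silyl ether, buffered with acetic acid to protect the electron-rich phenol from base and air.

Step 24
Reactants: 35 pentadeca-O-methyl ether of the target
Product: 36 CNP0192765.0
Conditions: BBr3 (excess), CH2Cl2, −78 °C to rt; then MeOH/H2O, under argon
Reagents that add atoms: none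
Why: Lewis acid-mediated cleavage of all fifteen aryl methyl ethers (bromide attacks the methyl group of each boron-complexed ether), with diaryl ether, furan and dioxin linkages inert to BBr3.

**Compound list**

1 | 3,4-dihydroxy-5-methoxybenzaldehyde | COc1cc(C=O)cc(O)c1O | starting material
2 | 4-(benzyloxy)-3-hydroxy-5-methoxybenzaldehyde | COc1cc(C=O)cc(O)c1OCc1ccccc1 | intermediate
3 | 4-(benzyloxy)-2-bromo-3-hydroxy-5-methoxybenzaldehyde | COc1cc(C=O)c(Br)c(O)c1OCc1ccccc1 | intermediate
4 | 4-(benzyloxy)-2-bromo-5-methoxy-3-(methoxymethoxy)benzaldehyde | COCOc1c(Br)c(C=O)cc(OC)c1OCc1ccccc1 | intermediate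
5 | 4-(benzyloxy)-2-bromo-5-methoxy-3-(methoxymethoxy)phenyl formate (formed in the flask) | COCOc1c(Br)c(OC=O)cc(OC)c1OCc1ccccc1 | intermediate
6 | 4-(benzyloxy)-2-bromo-5-methoxy-3-(methoxymethoxy)phenol | COCOc1c(Br)c(O)cc(OC)c1OCc1ccccc1 | intermediate
7 | 2-fluoro-4,6-dimethoxybenzaldehyde | COc1cc(F)c(C=O)c(OC)c1 | starting material
8 | 2-[4-(benzyloxy)-2-bromo-5-methoxy-3-(methoxymethoxy)phenoxy]-4,6-dimethoxybenzaldehyde | COCOc1c(Br)c(Oc2cc(OC)cc(OC)c2C=O)cc(OC)c1OCc1ccccc1 | intermediate
9 | 2-(benzyloxy)-3,7,9-trimethoxy-1-(methoxymethoxy)dibenzo[b,d]furan-6-carbaldehyde | O=Cc1c(OC)cc(OC)c2c1oc1cc(OC)c(OCc3ccccc3)c(OCOC)c12 | intermediate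
10 | 2-(benzyloxy)-3,7,9-trimethoxy-1-(methoxymethoxy)dibenzo[b,d]furan-6-yl formate (formed in the flask) | O=COc1c(OC)cc(OC)c2c1oc1cc(OC)c(OCc3ccccc3)c(OCOC)c12 | intermediate
11 | 2-(benzyloxy)-3,7,9-trimethoxy-1-(methoxymethoxy)dibenzo[b,d]furan-6-ol | Oc1c(OC)cc(OC)c2c1oc1cc(OC)c(OCc3ccccc3)c(OCOC)c12 | intermediate
12 | 1-bromo-3,5-dimethoxybenzene | COc1cc(Br)cc(OC)c1 | starting material
13 | 2-(benzyloxy)-6-(3,5-dimethoxyphenoxy)-3,7,9-trimethoxy-1-(methoxymethoxy)dibenzo[b,d]furan | COc1cc(OC)cc(Oc2c(OC)cc(OC)c3c2oc2cc(OC)c(OCc4ccccc4)c(OCOC)c23)c1 | intermediate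
14 | 6-(3,5-dimethoxyphenoxy)-3,7,9-trimethoxy-1-(methoxymethoxy)dibenzo[b,d]furan-2-ol | COc1cc(OC)cc(Oc2c(OC)cc(OC)c3c2oc2cc(OC)c(O)c(OCOC)c23)c1 | intermediate
15 | 6-(3,5-dimethoxyphenoxy)-3,7,9-trimethoxy-1-(methoxymethoxy)-2-[(triisopropylsilyl)oxy]dibenzo[b,d]furan | COc1cc(OC)cc(Oc2c(OC)cc(OC)c3c2oc2cc(OC)c(O[Si](C(C)C)(C(C)C)C(C)C)c(OCOC)c23)c1 | intermediate
16 | 6-(3,5-dimethoxyphenoxy)-3,7,9-trimethoxy-2-[(triisopropylsilyl)oxy]dibenzo[b,d]furan-1-ol | COc1cc(OC)cc(Oc2c(OC)cc(OC)c3c2oc2cc(OC)c(O[Si](C(C)C)(C(C)C)C(C)C)c(O)c23)c1 | intermediate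
17 | 3,4-dichloroanisole | COc1ccc(Cl)c(Cl)c1 | starting material
18 | (2,3-dichloro-6-methoxyphenyl)lithium (formed in the flask) | COc1ccc(Cl)c(Cl)c1[Li] | intermediate
19 | lithium (2,3-dichloro-6-methoxyphenyl)trimethoxyborate (formed in the flask) | [Li+].COc1ccc(Cl)c(Cl)c1[B-](OC)(OC)OC | intermediate
20 | 2,3-dichloro-6-methoxyphenol | COc1ccc(Cl)c(Cl)c1O | intermediate
21 | 2,3-dichloro-5-methoxy-1,4-benzoquinone | COC1=CC(=O)C(Cl)=C(Cl)C1=O | intermediate
22 | 3-chloro-5-methoxy-2-(dibenzofuran-1-yloxy)-1,4-benzoquinone, the aryl group being that of 16 with its silyl ether (formed in the flask) | COc1cc(OC)cc(Oc2c(OC)cc(OC)c3c2oc2cc(OC)c(O[Si](C(C)C)(C(C)C)C(C)C)c(OC4=C(Cl)C(=O)C(OC)=CC4=O)c23)c1 | intermediate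
23 | caesium phenoxide of desilylated 22 (formed in the flask) | [Cs+].COc1cc(OC)cc(Oc2c(OC)cc(OC)c3c2oc2cc(OC)c([O-])c(OC4=C(Cl)C(=O)C(OC)=CC4=O)c23)c1 | intermediate
24 | ring A–B–C–D dioxin-fused methoxyquinone | COc1cc(OC)cc(Oc2c(OC)cc(OC)c3c2oc2cc(OC)c4c(c23)OC2=C(O4)C(=O)C(OC)=CC2=O)c1 | intermediate
25 | ring A–B–C–D hydroquinone (D2 and D5 hydroxyls free) | COc1cc(OC)cc(Oc2c(OC)cc(OC)c3c2oc2cc(OC)c4c(c23)Oc2c(O4)c(O)c(OC)cc2O)c1 | intermediate
26 | ring A–B–C–D phenol, D2-O-triisopropylsilyl, D5 hydroxyl free | COc1cc(OC)cc(Oc2c(OC)cc(OC)c3c2oc2cc(OC)c4c(c23)Oc2c(O4)c(O)c(OC)cc2O[Si](C(C)C)(C(C)C)C(C)C)c1 | intermediate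
27 | 1-bromo-2-iodo-3,5-dimethoxybenzene | COc1cc(Br)c(I)c(OC)c1 | intermediate
28 | 2,2'-dibromo-4,4',6,6'-tetramethoxy-1,1'-biphenyl | COc1cc(Br)c(-c2c(Br)cc(OC)cc2OC)c(OC)c1 | intermediate
29 | 2,4,6-trimethoxyphenol | COc1cc(OC)c(O)c(OC)c1 | starting material
30 | 2,4-dimethoxy-6-(2,4,6-trimethoxyphenoxy)benzaldehyde | COc1cc(OC)c(C=O)c(Oc2c(OC)cc(OC)cc2OC)c1 | intermediate
31 | 2,4-dimethoxy-6-(2,4,6-trimethoxyphenoxy)phenyl formate (formed in the flask) | COc1cc(OC)c(OC=O)c(Oc2c(OC)cc(OC)cc2OC)c1 | intermediate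
32 | 2,4-dimethoxy-6-(2,4,6-trimethoxyphenoxy)phenol | COc1cc(OC)c(O)c(Oc2c(OC)cc(OC)cc2OC)c1 | intermediate
33 | 2-bromo-2'-[2,4-dimethoxy-6-(2,4,6-trimethoxyphenoxy)phenoxy]-4,4',6,6'-tetramethoxy-1,1'-biphenyl | COc1cc(Br)c(-c2c(OC)cc(OC)cc2Oc2c(OC)cc(OC)cc2Oc2c(OC)cc(OC)cc2OC)c(OC)c1 | intermediate
34 | pentadeca-O-methyl D2-O-triisopropylsilyl ether of the target | COc1cc(OC)cc(Oc2c(OC)cc(OC)c3c2oc2cc(OC)c4c(c23)Oc2c(O4)c(Oc3cc(OC)cc(OC)c3-c3c(OC)cc(OC)cc3Oc3c(OC)cc(OC)cc3Oc3c(OC)cc(OC)cc3OC)c(OC)cc2O[Si](C(C)C)(C(C)C)C(C)C)c1 | intermediate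
35 | pentadeca-O-methyl ether of the target (D2 hydroxyl free) | COc1cc(OC)cc(Oc2c(OC)cc(OC)c3c2oc2cc(OC)c4c(c23)Oc2c(O4)c(Oc3cc(OC)cc(OC)c3-c3c(OC)cc(OC)cc3Oc3c(OC)cc(OC)cc3Oc3c(OC)cc(OC)cc3OC)c(OC)cc2O)c1 | intermediate
36 | CNP0192765.0 | Oc1cc(O)cc(Oc2c(O)cc(O)c3c2oc2cc(O)c4c(c23)Oc2c(O)cc(O)c(Oc3cc(O)cc(O)c3-c3c(O)cc(O)cc3Oc3c(O)cc(O)cc3Oc3c(O)cc(O)cc3O)c2O4)c1 | target

**Step count**

Total: 24 steps. Longest linear sequence: 17 steps (steps 1–11, then 14, 15, 16, 22, 23, 24). The quinone (steps 12–13) and the arm (steps 17–21) are side branches.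

**Steps most likely to fail**

Step 14. The freed phenoxide may attack the aryloxy-bearing quinone carbon in an ipso (Smiles-type) fashion through a spiro ketal, which exchanges the two catechol oxygens before ring closure and erodes the orientation. Electron transfer from the electron-rich phenoxide to the quinone may also compete. Fallback: the second C–O bond is made on the aromatic level, where neither process is possible. The route sets out from 16 and 21 with K2CO3 only, and aryloxychloroquinone 22 is isolated. It is reduced with Na2S2O4 to the chlorohydroquinone F1, and both hydroxyls are methylated (MeI, K2CO3, acetone) to the trimethoxy aryl chloride F2. The silyl ether is cleaved (Bu4NF, AcOH) to the phenol F3, and the dioxin ring is closed by intramolecular palladium-catalysed C–O coupling of the aryl chloride (Pd(OAc)2, tBuXPhos, K3PO4, toluene, 100 °C) to the dibenzodioxin F4. Oxidative demethylation of the para-dimethoxy pair of ring D with (NH4)2Ce(NO3)6 in MeCN/H2O returns to quinone 24.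

Step 22. Carbon–oxygen bond formation between a doubly ortho-substituted phenol and an ortho-arylated bromide may be slow. The valuable arm bromide may then be consumed by protodebromination, and the silyl group may be lost or transferred under base so that the wrong oxygen is arylated. Fallback: the order of assembly is changed from convergent to linear, so that the electrophile of the hindered union is a cheap symmetrical compound that can be used in large excess. Phenol 26 is coupled under the same palladium catalysis with dibromide 28 (five equivalents) to give the ring A–E–F bromide F5. The G–H phenol 32 is then attached to F5 by a second C–O coupling, which gives 34.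

Step 21. Conversion at the hindered bromide may be low, and the product may react a second time to give the bis-ether. Fallback: the F–O–G ether is made by SNAr and the biaryl bond afterwards. Phenol 32 and fluoroaldehyde 7 (K2CO3, DMF, 120 °C) give the F–G–H aldehyde F6, and Baeyer–Villiger oxidation with methanolysis gives the phenol F7. Tf2O/pyridine gives the triflate F8, and Miyaura borylation (bis(pinacolato)diboron, PdCl2(dppf), KOAc, dioxane) gives the pinacol boronate F9. Suzuki–Miyaura coupling of F9 with iodide 27 (Pd(OAc)2, SPhos, K3PO4, toluene/H2O), selective for the C–I bond, returns to arm bromide 33.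

**Further compounds**

F1 | step 14 | chlorohydroquinone from reduction of 22 (silyl ether retained) | COc1cc(OC)cc(Oc2c(OC)cc(OC)c3c2oc2cc(OC)c(O[Si](C(C)C)(C(C)C)C(C)C)c(Oc4c(Cl)c(O)c(OC)cc4O)c23)c1
F2 | step 14 | 2-chloro-3,4,6-trimethoxyphenyl ether of the silylated ring A–B–C fragment | COc1cc(OC)cc(Oc2c(OC)cc(OC)c3c2oc2cc(OC)c(O[Si](C(C)C)(C(C)C)C(C)C)c(Oc4c(Cl)c(OC)c(OC)cc4OC)c23)c1
F3 | step 14 | desilylated phenol of F2 | COc1cc(OC)cc(Oc2c(OC)cc(OC)c3c2oc2cc(OC)c(O)c(Oc4c(Cl)c(OC)c(OC)cc4OC)c23)c1
F4 | step 14 | ring A–B–C–D dibenzodioxin with ring D as 2,4,5-trimethoxy arene | COc1cc(OC)cc(Oc2c(OC)cc(OC)c3c2oc2cc(OC)c4c(c23)Oc2c(O4)c(OC)c(OC)cc2OC)c1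
F5 | step 22 | ring A–E–F bromide (26 etherified at D5 with one aryl of 28) | COc1cc(OC)cc(Oc2c(OC)cc(OC)c3c2oc2cc(OC)c4c(c23)Oc2c(O4)c(Oc3cc(OC)cc(OC)c3-c3c(OC)cc(OC)cc3Br)c(OC)cc2O[Si](C(C)C)(C(C)C)C(C)C)c1
F6 | step 21 | 2-[2,4-dimethoxy-6-(2,4,6-trimethoxyphenoxy)phenoxy]-4,6-dimethoxybenzaldehyde | O=Cc1c(OC)cc(OC)cc1Oc1c(OC)cc(OC)cc1Oc1c(OC)cc(OC)cc1OC
F7 | step 21 | 2-[2,4-dimethoxy-6-(2,4,6-trimethoxyphenoxy)phenoxy]-4,6-dimethoxyphenol | Oc1c(OC)cc(OC)cc1Oc1c(OC)cc(OC)cc1Oc1c(OC)cc(OC)cc1OC
F8 | step 21 | trifluoromethanesulfonate of F7 | FC(F)(F)S(=O)(=O)Oc1c(OC)cc(OC)cc1Oc1c(OC)cc(OC)cc1Oc1c(OC)cc(OC)cc1OC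
F9 | step 21 | pinacol boronate of the F–G–H unit | CC1(C)OB(OC1(C)C)c1c(OC)cc(OC)cc1Oc1c(OC)cc(OC)cc1Oc1c(OC)cc(OC)cc1OC
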